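**Lifetime first.** Start from 6.85 min, the mean lifetime of the intermediate, one over the sum of the rate constants of its two exits, on to target and back to starting material and partner.

    target ⇌ isomer of the product (K1 = 3.52, k1 = 0.00103 s⁻¹)
    intermediate → target (k2 = 0.00156 s⁻¹)
    starting material + partner ⇌ intermediate (K3 = 22.8 M⁻¹, k3 = 0.0199 M⁻¹ s⁻¹)

| setting | delta | zeta | gamma | beta |
|---|---|---|---|---|
| starting material | 0.11 M | 0.11 M | 0.11 M (fed, over 20.0 min) | 0.11 M |
| partner | 0.121 M | 0.121 M | 0.121 M | 0.121 M |
| remark | one stirred flow tank at steady state, fed with the mixture as stated, mean residence time 20 min | everything together in a closed stirred flask, run for 20 min | all but starting material at the start; starting material goes in evenly over 20.0 min, the run ends at 20 min | a single well-mixed tank run continuously and read at steady state, 60.0 min in it on average |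
| time |  | 20 min | 20 min |  |

- the stated concentrations are those of everything mixed, before any reaction; amounts are the same in each set-up
- the feed brings no volume worth counting
- run time (zeta): 20 min

1. the set-up with the highest amount of intermediate at the outlet or at the end, in percent of the starting material put in ("none" if the first two lie within 2 percentage points) (delta / zeta / gamma / beta / none)
2. amount of intermediate at the outlet or at the end, in percent of the starting material put in, delta
3. amount of intermediate at the outlet or at the end, in percent of the starting material put in, zeta
4. amount of intermediate at the outlet or at the end, in percent of the starting material put in, gamma
5. amount of intermediate at the outlet or at the end, in percent of the starting material put in, beta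

**Closed flask.** Write a, b and i for starting material, partner and intermediate as fractions of the starting material put in. At the charged partner, starting material reacts with a time of 6.92 min, about equal to the lifetime, so hold partner constant (pseudo-first-order) and treat the two times as one. Zeta then ends after 2.92 lifetimes with i at 15.8%. Object at once on two counts: b starts at just 1.10 and falls with a, which lowers i, while the lifetime counts as lost the 35.9% of the exit that goes back to starting material and can form intermediate again, which raises i; the two pull opposite ways, so take this figure as rough.

**Dosed flask.** Run the same reckoning for gamma, where one lifetime of feed brings 34.3% of the charge and the feed lasts to the end, which gives i near 27.0%. Object again: the same two corrections pull opposite ways here, so this figure is rough as well. The two estimates stand 11 percentage points apart, so expect gamma above zeta and leave the size of the gap open.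

**Tank delta.** The outlet is a third exit, so add its rate to the lifetime's and get a holding time of 5.10 min; i is the formation rate per charge, the forward constant times the charged starting material times a times b, multiplied by this holding time. But part of what forms returns, so multiply by 0.733 in the balance. The fraction consumed then equals 1.92 times a times b, with b equal to a plus 0.100. This gives a = 47.5% and i = 18.3%.

**The forecast.** It gives 18.3% for delta, 19.5% for zeta, 24.4% for gamma and 10.4% for beta, and names gamma as best, on the ground that “Slow feeding keeps partner in excess and delays formation”.

**The result.** The simulation gives 18.3%, 19.6%, 24.5% and 10.4% in the same order, and gamma is highest. Gamma ends with 51.1% of the charge still as starting material, against 33.8% in zeta. Now use the lifetime on beta: its longer residence raises the holding time just to 6.15 min from 5.10 min in delta, while a stands at 31.2%, and the tank rule then gives i = 10.4%.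

The constants were set for the occasion; the run is a simulation.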